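**Retrosynthetic overview** (locants: decalin C1–C10 as in labdanes, then C9–C11–C12–C13(CH3)(OO)–C14–C15–C16(OO)–C17(CH3)–C18O2Me)
1. 1,2-Dioxane last: C16–O by 6-exo oxa-Michael of a C13 hydroperoxide, C13–O by Co/O2/silane peroxidation of the C13 methylidene of triene ester 22.
2. 22 comes from 3-hydroxy decalin 20 by C3 deoxygenation; 20 comes from acyclic epoxy-polyene allyl sulfone 18 in one radical cascade (key step): Ti(III) epoxide opening, C4–C5 then C9–C10 bond formation (ring A, then ring B), C7=C8 by loss of PhSO2•.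
3. 18 comes from C6–C7 alkylation of allyl sulfone 17 with (R)-epoxygeranyl bromide 8; the (R)-epoxide is the only source of absolute configuration for the decalin.
4. 8 comes from methyl geranate (organocopper + ynoate), Shi epoxidation, reduction and bromination; 17 comes from a symmetric bis-enoate (double Johnson–Claisen, double Wittig) by mono-reduction and sulfinate displacement.
5. Ring order: A and B together in the key step, dioxane at the end.

Assumption: the phosphorane, sodium benzenesulfinate, Shi ketone, thiocarbonyldiimidazole and the silanes are commercial reagents, not starting materials; every carbon source counted as a starting material has at most 8 non-hydrogen atoms.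

**Step 1**
Reactants: 1 5-bromo-2-methylpent-2-ene; 2 methyl but-2-ynoate
Product: 4 methyl (2E)-3,7-dimethylocta-2,6-dienoate, via Grignard reagent 3 (not isolated)
Conditions: Mg, THF; CuBr·SMe2 (1.0 equiv), −78 °C; then 2, −78 °C; MeOH, aq NH4Cl
Reagents that add atoms: none
Why: Syn-carbocupration of the alkynoate (organocopper conjugate addition) and protonation with retention at −78 °C place the new chain trans to the ester, giving the E-trisubstituted alkene; no stereocentre is formed.

**Step 2**
Reactants: 4 methyl (2E)-3,7-dimethylocta-2,6-dienoate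
Product: 5 methyl (2E)-5-[(2R)-3,3-dimethyloxiran-2-yl]-3-methylpent-2-enoate
Conditions: D-fructose-derived Shi ketone (30 mol %), Oxone, K2CO3, Bu4NHSO4, MeCN–DMM/aq borate buffer pH 10.5, 0 °C
Reagents that add atoms: Oxone (potassium peroxymonosulfate), [K+].[O-]S(=O)(=O)OO
Why: Shi asymmetric epoxidation attacks only the electron-rich 6,7-alkene (the enoate alkene is inert to dioxiranes), and the D-fructose-derived ketone gives the (R)-epoxide (expected 90–95 % ee, which is the ee carried to the target).

**Step 3**
Reactants: 5 methyl (2E)-5-[(2R)-3,3-dimethyloxiran-2-yl]-3-methylpent-2-enoate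
Product: 6 (2E)-5-[(2R)-3,3-dimethyloxiran-2-yl]-3-methylpent-2-en-1-ol
Conditions: DIBAL-H (2.2 equiv), CH2Cl2, −78 °C; Rochelle salt
Reagents that add atoms: none
Why: DIBAL-H 1,2-reduction of the conjugated ester to the allylic alcohol at −78 °C leaves the trisubstituted epoxide and its stereocentre untouched.

**Step 4**
Reactants: 6 (2E)-5-[(2R)-3,3-dimethyloxiran-2-yl]-3-methylpent-2-en-1-ol
Product: 8 (3R)-3-[(3E)-5-bromo-3-methylpent-3-en-1-yl]-2,2-dimethyloxirane, via allylic mesylate 7 (not isolated)
Conditions: MsCl, Et3N, THF, −40 °C; then LiBr, −40 → 0 °C; used crude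
Reagents that add atoms: lithium bromide, [Li+].[Br-]
Why: Mesylation followed by SN2 displacement with bromide at the primary allylic carbon keeps the E geometry and the epoxide intact.

**Step 5**
Reactants: 9 2-methylidenepropane-1,3-diol; 10 trimethyl orthoacetate
Product: 12 dimethyl 4-methylideneheptanedioate, via mono-Claisen hydroxy ester 11 (not isolated)
Conditions: 10 (6 equiv), EtCO2H (cat.), 140 °C, MeOH distilled off
Reagents that add atoms: none
Why: Double Johnson–Claisen rearrangement, in which each [3,3] shift regenerates a 2-substituted allylic alcohol unit so that the second OH rearranges in the same way to the symmetric diester; no stereocentre.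

**Step 6**
Reactants: 12 dimethyl 4-methylideneheptanedioate
Product: 14 dimethyl (2E,9E)-2,10-dimethyl-6-methylideneundeca-2,9-dienedioate, via dialdehyde 13 (not isolated)
Conditions: DIBAL-H (2.1 equiv), CH2Cl2, −78 °C; then Ph3P=C(CH3)CO2Me (2.5 equiv), −78 °C → rt
Reagents that add atoms: methyl 2-(triphenyl-λ5-phosphanylidene)propanoate, COC(=O)C(C)=P(c1ccccc1)(c1ccccc1)c1ccccc1
Why: One-pot DIBAL half-reduction and Wittig olefination, in which the stabilised α-methyl ylide gives the E-trisubstituted enoate (>95:5) on both arms.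

**Step 7**
Reactants: 14 dimethyl (2E,9E)-2,10-dimethyl-6-methylideneundeca-2,9-dienedioate
Product: 15 methyl (2E,9E)-11-hydroxy-2,10-dimethyl-6-methylideneundeca-2,9-dienoate
Conditions: DIBAL-H (2.0 equiv), CH2Cl2, −78 °C; recovered 14 recycled
Reagents that add atoms: none
Why: Statistical mono-reduction of a symmetric diester by DIBAL-H 1,2-reduction (about 45 % per pass, diester recovered) differentiates the two identical arms.

**Step 8**
Reactants: 15 methyl (2E,9E)-11-hydroxy-2,10-dimethyl-6-methylideneundeca-2,9-dienoate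
Product: 17 methyl (2E,9E)-2,10-dimethyl-6-methylidene-11-(phenylsulfonyl)undeca-2,9-dienoate, via allylic mesylate 16 (not isolated)
Conditions: MsCl, Et3N, CH2Cl2, −20 °C; then PhSO2Na, DMF, rt
Reagents that add atoms: sodium benzenesulfinate, [Na+].[O-]S(=O)c1ccccc1
Why: Mesylation and SN2 S-alkylation of sulfinate give the primary E-allyl sulfone, the thermodynamically preferred regioisomer.

**Step 9**
Reactants: 17 methyl (2E,9E)-2,10-dimethyl-6-methylidene-11-(phenylsulfonyl)undeca-2,9-dienoate; 8 (3R)-3-[(3E)-5-bromo-3-methylpent-3-en-1-yl]-2,2-dimethyloxirane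
Product: 18 methyl (2E,9E,13E)-16-[(2R)-3,3-dimethyloxiran-2-yl]-2,10,14-trimethyl-6-methylidene-11-(phenylsulfonyl)hexadeca-2,9,13-trienoate (1:1 at C11)
Conditions: LiHMDS (1.05 equiv) added to 17 + 8, THF, −78 → −40 °C
Reagents that add atoms: none
Why: α-Alkylation of the lithiated allyl sulfone (Julia/Biellmann-type coupling) is selective because the sulfone α-CH2 is the most acidic site and the epoxide is inert at −78 °C; the new sulfone-bearing centre forms 1:1 and is destroyed in step 10.

**Step 10 (key step)**
Reactants: 18 methyl (2E,9E,13E)-16-[(2R)-3,3-dimethyloxiran-2-yl]-2,10,14-trimethyl-6-methylidene-11-(phenylsulfonyl)hexadeca-2,9,13-trienoate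
Product: 20 methyl (2E)-8-[(1R,4aS,6R,8aS)-6-hydroxy-2,5,5,8a-tetramethyl-1,4,4a,5,6,7,8,8a-octahydronaphthalen-1-yl]-2-methyl-6-methylideneoct-2-enoate, via trimethylsilyl ether 19 (not isolated)
Conditions: Cp2TiCl2 (0.3 equiv), Mn (8 equiv), TMSCl (4 equiv), 2,4,6-collidine (7 equiv), THF (0.02 M), rt; then K2CO3, MeOH
Reagents that add atoms: none
Why: Proposed new method: Cp2Ti(III)Cl opens the epoxide by single-electron transfer at the tertiary C–O bond, the β-titanoxy C4 radical closes ring A 6-endo onto C5 through a chair with the C3–O group equatorial so that the (R)-epoxide dictates the ent-labdane sense (H5 anti to the C10 methyl), the C10 radical closes ring B 6-endo onto C9 through the trans-decalin chair with the E-alkene placing the side chain equatorial (H9 anti to the C10 methyl), and the β-sulfonyl C8 radical then expels PhSO2• so that the C7=C8 alkene forms regiospecifically from either sulfone epimer and the cascade cannot run on to the C13 methylidene; the closest known reactions are the titanocene(III) epoxypolyene radical cyclisation (which normally ends in exocyclic alkenes) and radical allylation with allyl sulfones by addition–fragmentation.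

**Step 11**
Reactants: 20 (3-hydroxy decalin from step 10)
Product: 22 methyl (2E)-2-methyl-6-methylidene-8-[(1R,4aR,8aR)-2,5,5,8a-tetramethyl-1,4,4a,5,6,7,8,8a-octahydronaphthalen-1-yl]oct-2-enoate, via imidazolyl thiocarbonate 21 (not isolated)
Conditions: 1,1′-thiocarbonyldiimidazole, DMAP, DCE, 80 °C; evaporate; Bu3SnH, AIBN, toluene, 100 °C
Reagents that add atoms: none
Why: Barton–McCombie deoxygenation removes the C3 oxygen through a secondary ring radical that cannot reach any alkene, so C5, C9 and C10 are unchanged.

**Step 12**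
Reactants: 22 (triene ester from step 11)
Product: 23 methyl (2E)-2,6-dimethyl-8-[(1R,4aR,8aR)-2,5,5,8a-tetramethyl-1,4,4a,5,6,7,8,8a-octahydronaphthalen-1-yl]-6-[(triethylsilyl)peroxy]oct-2-enoate (1:1 at C6 of the chain = C13)
Conditions: Co(thd)2 (10 mol %), Et3SiH (2 equiv), O2 (1 atm), DCE, rt, stopped at about 80 % conversion
Reagents that add atoms: dioxygen, O=O; triethylsilane, CC[SiH](CC)CC
Why: Mukaiyama–Isayama hydroperoxysilylation (Co–H hydrogen-atom transfer, O2 capture of the tertiary radical) favours the unhindered 1,1-disubstituted alkene over the hindered C7=C8 alkene and the electron-poor enoate; C13 forms without facial control (about 1:1) because its two CH2CH2 arms differ only remotely.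

**Step 13**
Reactants: 23 (silyl peroxide from step 12)
Product: 25 methyl (2S)-2-[(3S,6S)-6-methyl-6-{2-[(1R,4aR,8aR)-2,5,5,8a-tetramethyl-1,4,4a,5,6,7,8,8a-octahydronaphthalen-1-yl]ethyl}-1,2-dioxan-3-yl]propanoate, via hydroperoxide 24 (not isolated)
Conditions: HCl (cat.), MeOH, 0 °C; concentrate; Et2NH (0.5 equiv), CF3CH2OH, rt; preparative HPLC
Reagents that add atoms: none
Why: Acidic methanolysis frees the tertiary hydroperoxide, which closes by amine-mediated 6-exo oxa-Michael addition through a chair with the C16 substituent equatorial, and C17 is set by enolate protonation (expected to favour the 16,17-anti isomer by analogy with the exocyclic effect known for α-ester radicals beside ring oxygen); the (13S,16S,17S) target is estimated at 15–25 % of the cyclised material and, since the decalin is enantiomerically defined, every other isomer is a diastereomer removable by HPLC.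

**Compound list**
1 | 5-bromo-2-methylpent-2-ene | CC(C)=CCCBr | starting material
2 | methyl but-2-ynoate | CC#CC(=O)OC | starting material
3 | (4-methylpent-3-en-1-yl)magnesium bromide | CC(C)=CCC[Mg]Br | intermediate
4 | methyl (2E)-3,7-dimethylocta-2,6-dienoate | CC(C)=CCC/C(C)=C/C(=O)OC | intermediate
5 | methyl (2E)-5-[(2R)-3,3-dimethyloxiran-2-yl]-3-methylpent-2-enoate | CC1(C)O[C@@H]1CC/C(C)=C/C(=O)OC | intermediate
6 | (2E)-5-[(2R)-3,3-dimethyloxiran-2-yl]-3-methylpent-2-en-1-ol | CC1(C)O[C@@H]1CC/C(C)=C/CO | intermediate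
7 | (2E)-5-[(2R)-3,3-dimethyloxiran-2-yl]-3-methylpent-2-en-1-yl methanesulfonate | CC1(C)O[C@@H]1CC/C(C)=C/COS(C)(=O)=O | intermediate
8 | (3R)-3-[(3E)-5-bromo-3-methylpent-3-en-1-yl]-2,2-dimethyloxirane | CC1(C)O[C@@H]1CC/C(C)=C/CBr | intermediate
9 | 2-methylidenepropane-1,3-diol | C=C(CO)CO | starting material
10 | trimethyl orthoacetate | CC(OC)(OC)OC | starting material
11 | methyl 4-(hydroxymethyl)pent-4-enoate | COC(=O)CCC(=C)CO | intermediate
12 | dimethyl 4-methylideneheptanedioate | COC(=O)CCC(=C)CCC(=O)OC | intermediate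
13 | 4-methylideneheptanedial | O=CCCC(=C)CCC=O | intermediate
14 | dimethyl (2E,9E)-2,10-dimethyl-6-methylideneundeca-2,9-dienedioate | COC(=O)/C(C)=C/CCC(=C)CC/C=C(\C)C(=O)OC | intermediate
15 | methyl (2E,9E)-11-hydroxy-2,10-dimethyl-6-methylideneundeca-2,9-dienoate | COC(=O)/C(C)=C/CCC(=C)CC/C=C(\C)CO | intermediate
16 | methyl (2E,9E)-2,10-dimethyl-6-methylidene-11-(methylsulfonyloxy)undeca-2,9-dienoate | COC(=O)/C(C)=C/CCC(=C)CC/C=C(\C)COS(C)(=O)=O | intermediate
17 | methyl (2E,9E)-2,10-dimethyl-6-methylidene-11-(phenylsulfonyl)undeca-2,9-dienoate | COC(=O)/C(C)=C/CCC(=C)CC/C=C(\C)CS(=O)(=O)c1ccccc1 | intermediate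
18 | methyl (2E,9E,13E)-16-[(2R)-3,3-dimethyloxiran-2-yl]-2,10,14-trimethyl-6-methylidene-11-(phenylsulfonyl)hexadeca-2,9,13-trienoate (both C11 epimers) | COC(=O)/C(C)=C/CCC(=C)CC/C=C(\C)C(C/C=C(\C)CC[C@H]1OC1(C)C)S(=O)(=O)c1ccccc1 | intermediate
19 | trimethylsilyl ether of 20 (same configuration) | COC(=O)/C(C)=C/CCC(=C)CC[C@@H]1C(C)=CC[C@@H]2C(C)(C)[C@H](O[Si](C)(C)C)CC[C@@]12C | intermediate
20 | methyl (2E)-8-[(1R,4aS,6R,8aS)-6-hydroxy-2,5,5,8a-tetramethyl-1,4,4a,5,6,7,8,8a-octahydronaphthalen-1-yl]-2-methyl-6-methylideneoct-2-enoate (trans-decalin, equatorial OH cis to the angular methyl) | COC(=O)/C(C)=C/CCC(=C)CC[C@@H]1C(C)=CC[C@@H]2C(C)(C)[C@H](O)CC[C@@]12C | intermediate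
21 | O-ester of 20 with 1H-imidazole-1-carbothioic acid (same configuration) | COC(=O)/C(C)=C/CCC(=C)CC[C@@H]1C(C)=CC[C@@H]2C(C)(C)[C@H](OC(=S)n3ccnc3)CC[C@@]12C | intermediate
22 | methyl (2E)-2-methyl-6-methylidene-8-[(1R,4aR,8aR)-2,5,5,8a-tetramethyl-1,4,4a,5,6,7,8,8a-octahydronaphthalen-1-yl]oct-2-enoate | COC(=O)/C(C)=C/CCC(=C)CC[C@@H]1C(C)=CC[C@@H]2C(C)(C)CCC[C@@]12C | intermediate
23 | methyl (2E)-2,6-dimethyl-8-[(1R,4aR,8aR)-2,5,5,8a-tetramethyl-1,4,4a,5,6,7,8,8a-octahydronaphthalen-1-yl]-6-[(triethylsilyl)peroxy]oct-2-enoate (6RS) | COC(=O)/C(C)=C/CCC(C)(OO[Si](CC)(CC)CC)CC[C@@H]1C(C)=CC[C@@H]2C(C)(C)CCC[C@@]12C | intermediate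
24 | methyl (2E)-6-hydroperoxy-2,6-dimethyl-8-[(1R,4aR,8aR)-2,5,5,8a-tetramethyl-1,4,4a,5,6,7,8,8a-octahydronaphthalen-1-yl]oct-2-enoate (6RS) | COC(=O)/C(C)=C/CCC(C)(OO)CC[C@@H]1C(C)=CC[C@@H]2C(C)(C)CCC[C@@]12C | intermediate
25 | methyl (2S)-2-[(3S,6S)-6-methyl-6-{2-[(1R,4aR,8aR)-2,5,5,8a-tetramethyl-1,4,4a,5,6,7,8,8a-octahydronaphthalen-1-yl]ethyl}-1,2-dioxan-3-yl]propanoate | COC(=O)[C@@H](C)[C@@H]1CC[C@](C)(CC[C@@H]2C(C)=CC[C@@H]3C(C)(C)CCC[C@@]23C)OO1 | target

**Step count and risks**
Total steps: 13. Longest linear sequence: 9 (steps 1–4, then 9–13; the other branch, steps 5–8 then 9–13, is also 9).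

Most likely to fail:

Step 10. The bicyclisation with sulfonyl-radical termination is untested; the realistic problems are premature reduction or elimination of the C4 radical, low turnover once sulfinate binds titanium, and a modest yield (35–50 % would be normal for this class). The fallback sets out from 18 and comes back at 20. The epoxide is isomerised with diethylaluminium 2,2,6,6-tetramethylpiperidide (toluene, 0 °C) to the allylic alcohol methyl (2E,9E,13E,17R)-17-hydroxy-2,10,14,18-tetramethyl-6-methylidene-11-(phenylsulfonyl)nonadeca-2,9,13,18-tetraenoate F1. The same C3-oxygenated C4 radical is then generated by metal-hydride hydrogen-atom transfer to the isopropenyl group (Co(salen)Cl cat., PhSiH3, benzene, rt). Cyclisation and loss of PhSO2• follow as before; the sulfonyl radical is captured by Co(II) and exchanged for hydride by the silane, so hydrogen-atom transfer to the C13 methylidene is only a reversible side equilibrium. This replaces electron-transfer initiation by hydrogen-atom-transfer initiation and removes Ti(III) and TMSCl.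

Step 12. The Co–H may also attack the C7=C8 alkene or the enoate, and the step gives no control at C13, which halves the maximum yield of target. The fallback sets out from 22 and comes back at 24. Markovnikov peroxymercuration (Hg(OAc)2, concentrated H2O2, CH2Cl2, 0 °C) is governed by steric access and reacts only at the 1,1-disubstituted alkene, giving methyl (2E)-6-[(acetyloxymercurio)methyl]-6-hydroperoxy-2-methyl-8-[(1R,4aR,8aR)-2,5,5,8a-tetramethyl-1,4,4a,5,6,7,8,8a-octahydronaphthalen-1-yl]oct-2-enoate F2. Alkaline NaBH4 demercuration then gives hydroperoxide 24 directly. C13 remains 1:1 in this fallback as well.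

Step 13. The oxa-Michael closure has little intrinsic 3,6-selectivity (methyl and CH2CH2R are similar in size), and the protonation selectivity at C17 is an expectation, not a known result. The fallback sets out from 24 and comes back at 25 without a new compound (F0). The ring is closed by a radical chain instead of a base: di-tert-butyl hyponitrite (10 mol %), tert-dodecanethiol (0.5 M), degassed benzene, 40 °C. The tertiary peroxyl radical adds 6-exo to C16, and the resulting α-ester radical at C17, which sits beside the ring oxygen, takes hydrogen from the thiol with the anti preference of the exocyclic effect. The thiol concentration is kept high so that hydrogen transfer outruns epoxide formation from the β-peroxy radical.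

**Further compounds**
F1 | step 10 | methyl (2E,9E,13E,17R)-17-hydroxy-2,10,14,18-tetramethyl-6-methylidene-11-(phenylsulfonyl)nonadeca-2,9,13,18-tetraenoate | COC(=O)/C(C)=C/CCC(=C)CC/C=C(\C)C(C/C=C(\C)CC[C@@H](O)C(C)=C)S(=O)(=O)c1ccccc1
F2 | step 12 | methyl (2E)-6-[(acetyloxymercurio)methyl]-6-hydroperoxy-2-methyl-8-[(1R,4aR,8aR)-2,5,5,8a-tetramethyl-1,4,4a,5,6,7,8,8a-octahydronaphthalen-1-yl]oct-2-enoate | COC(=O)/C(C)=C/CCC(C[Hg]OC(C)=O)(OO)CC[C@@H]1C(C)=CC[C@@H]2C(C)(C)CCC[C@@]12C
F0 | step 13 | none | none
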